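**Retrosynthetic overview**

1. The route rests on the furan ring of the target: O1, C2 (bearing the quinone ring), C3 (an unsubstituted CH), C4 (bearing the (S)-acyloxy side chain) and C5 (CH). The C3–C4 bond is disconnected as the ring alkene of a 2,5-dihydrofuran, made by ring-closing metathesis of an oxygen-linked diene 12 (vinyl group on the aryl-bearing carbon, 1,1-disubstituted alkene on the carbinol side).
2. After ring closure the dihydrofuran is dehydrogenated to the furan, and the 1,4-dimethoxybenzene ring is oxidised to the quinone last.
3. Diene 12 comes from the (S)-allylic alcohol 10 by acylation, 10 from enone 9 by oxazaborolidine-catalysed reduction, and 9 from a chromium-mediated coupling of bromoallyl ether 5 with 4-methylpent-3-enal followed by reoxidation. Ether 5 comes from 2,5-dimethoxybenzaldehyde, a vinyl Grignard reagent and 2,3-dibromopropene.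
4. Ring order: the benzene ring is bought; the furan ring is closed in step 8 as a dihydrofuran and aromatised in step 9; the benzene ring becomes the quinone in step 10.

Key step: step 8

Remark on the chemistry: the ring carbon that carries the aryl group is introduced racemic and carried as both epimers, because it becomes sp2 in step 9. Only the carbinol centre, set in step 6, is controlled.

**Step 1**
Reactants: 1 2,5-dimethoxybenzaldehyde
Product: 2 1-(2,5-dimethoxyphenyl)prop-2-en-1-ol (racemic)
Conditions: CH2=CHMgBr (1.2 equiv), THF, 0 °C; then H2O/aq NH4Cl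
Reagents that add atoms: vinylmagnesium bromide, C=C[Mg]Br
Why: Grignard 1,2-addition of the vinyl nucleophile to the aryl aldehyde; the new carbinol centre forms as a racemate, which is acceptable because this carbon is aromatised later.

**Step 2**
Reactants: 2 1-(2,5-dimethoxyphenyl)prop-2-en-1-ol; 3 2,3-dibromopropene
Product: 5 2-{1-[(2-bromoprop-2-en-1-yl)oxy]prop-2-en-1-yl}-1,4-dimethoxybenzene (racemic), via sodium 1-(2,5-dimethoxyphenyl)prop-2-en-1-olate 4 (not isolated)
Conditions: NaH, THF, 0 °C; then 3, Bu4NI (cat.), 0 °C to rt
Reagents that add atoms: none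
Why: Williamson ether synthesis, in which the alkoxide displaces the allylic bromide of 3 by SN2 while the vinylic C–Br bond is inert to substitution and is kept for step 4.

**Step 3**
Reactants: 6 4-methylpent-3-en-1-ol
Product: 7 4-methylpent-3-enal
Conditions: Dess–Martin periodinane, pyridine, CH2Cl2, 0 °C to rt; used at once without purification
Reagents that add atoms: none
Why: Dess–Martin oxidation stops at the aldehyde under buffered, near-neutral conditions that should keep the β,γ double bond from moving into conjugation.

**Step 4**
Reactants: 5 2-{1-[(2-bromoprop-2-en-1-yl)oxy]prop-2-en-1-yl}-1,4-dimethoxybenzene; 7 4-methylpent-3-enal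
Product: 8 2-({[1-(2,5-dimethoxyphenyl)prop-2-en-1-yl]oxy}methyl)-6-methylhepta-1,5-dien-3-ol (all four stereoisomers)
Conditions: CrCl2 (4 equiv), NiCl2 (2 mol %), DMF, rt
Reagents that add atoms: none
Why: Nozaki–Hiyama–Kishi coupling, in which zerovalent nickel inserts into the vinylic C–Br bond, the alkenyl group passes to trivalent chromium and adds selectively to the aldehyde without touching the ethers or the other alkenes; the carbinol centre forms without control and is erased in step 5.

**Step 5**
Reactants: 8 2-({[1-(2,5-dimethoxyphenyl)prop-2-en-1-yl]oxy}methyl)-6-methylhepta-1,5-dien-3-ol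
Product: 9 2-({[1-(2,5-dimethoxyphenyl)prop-2-en-1-yl]oxy}methyl)-6-methylhepta-1,5-dien-3-one (racemic)
Conditions: Dess–Martin periodinane, pyridine, CH2Cl2, 0 °C
Reagents that add atoms: none
Why: Dess–Martin oxidation of the secondary allylic alcohol to the α-methylene ketone is mild and buffered, so the skipped prenyl alkene on the other side of the carbonyl should stay out of conjugation.

**Step 6**
Reactants: 9 2-({[1-(2,5-dimethoxyphenyl)prop-2-en-1-yl]oxy}methyl)-6-methylhepta-1,5-dien-3-one
Product: 10 (3S)-2-({[1-(2,5-dimethoxyphenyl)prop-2-en-1-yl]oxy}methyl)-6-methylhepta-1,5-dien-3-ol (both epimers at the aryl-bearing carbon)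
Conditions: (R)-2-methyl-CBS-oxazaborolidine (20 mol %), catecholborane (1.5 equiv), toluene, −78 °C; then H2O, aq NaHCO3
Reagents that add atoms: none
Why: Corey–Bakshi–Shibata reduction, in which the ketone binds the oxazaborolidine boron with the α-branched alkenyl group as the large substituent and the primary alkyl chain as the small one, so the (R)-catalyst should deliver hydride to the face that gives the (S)-carbinol; catecholborane at low temperature avoids hydroboration of the three alkenes.

**Step 7**
Reactants: 10 (3S)-2-({[1-(2,5-dimethoxyphenyl)prop-2-en-1-yl]oxy}methyl)-6-methylhepta-1,5-dien-3-ol; 11 3-methylbut-2-enoic acid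
Product: 12 (3S)-2-({[1-(2,5-dimethoxyphenyl)prop-2-en-1-yl]oxy}methyl)-6-methylhepta-1,5-dien-3-yl 3-methylbut-2-enoate (both epimers at the aryl-bearing carbon)
Conditions: DCC, DMAP (cat.), CH2Cl2, 0 °C to rt
Reagents that add atoms: none
Why: Steglich esterification acylates at oxygen, so the carbinol configuration is retained, and it avoids the ketene pathway by which the acid chloride with amine base can shift the ester double bond out of conjugation.

**Step 8**
Reactants: 12 (3S)-2-({[1-(2,5-dimethoxyphenyl)prop-2-en-1-yl]oxy}methyl)-6-methylhepta-1,5-dien-3-yl 3-methylbut-2-enoate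
Product: 13 (1S)-1-[5-(2,5-dimethoxyphenyl)-2,5-dihydrofuran-3-yl]-4-methylpent-3-en-1-yl 3-methylbut-2-enoate (both epimers at the aryl-bearing ring carbon)
Conditions: second-generation Grubbs catalyst RuCl2(=CHPh)(PCy3)(H2IMes) (5 mol %), CH2Cl2 (0.005 M), 40 °C
Reagents that add atoms: none
Why: Ring-closing olefin metathesis by the metallacyclobutane mechanism: the ruthenium benzylidene exchanges first with the unhindered monosubstituted vinyl group, the new alkylidene adds across the nearby 1,1-disubstituted alkene in a [2+2] step, and cycloreversion of the ruthenacyclobutane releases the C3=C4 ring alkene while ethene leaves. The closest known reaction type is the closure of allyl 2-substituted-allyl ethers to 3-substituted 2,5-dihydrofurans with this catalyst. The ring closes as a five-membered oxacycle from an oxygen-linked 1,6-diene, the new bond being the ring alkene itself. No stereocentre is formed; the (S)-carbinol centre lies outside the reacting bonds and the aryl-bearing carbon remains a mixture. The selectivity needed is the pairing of these two alkenes among four: the prenyl alkene is trisubstituted and could only close a strained four-membered or a slow eight-membered ring, and the senecioate alkene is trisubstituted and electron-poor, so neither should compete with a five-ring closure run at high dilution.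

**Step 9**
Reactants: 13 (1S)-1-[5-(2,5-dimethoxyphenyl)-2,5-dihydrofuran-3-yl]-4-methylpent-3-en-1-yl 3-methylbut-2-enoate
Product: 14 (1S)-1-[5-(2,5-dimethoxyphenyl)furan-3-yl]-4-methylpent-3-en-1-yl 3-methylbut-2-enoate
Conditions: DDQ (1.2 equiv), 1,4-dioxane (dry), rt to 60 °C
Reagents that add atoms: none
Why: Dehydrogenative aromatisation, in which DDQ abstracts hydride from the ring C–H that is benzylic, allylic and next to oxygen, and loss of a proton from the ring CH2 of the resulting oxocarbenium ion gives the furan; the side-chain stereocentre is not involved.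

**Step 10**
Reactants: 14 (1S)-1-[5-(2,5-dimethoxyphenyl)furan-3-yl]-4-methylpent-3-en-1-yl 3-methylbut-2-enoate
Product: 15 (1S)-1-[5-(3,6-dioxocyclohexa-1,4-dien-1-yl)furan-3-yl]-4-methylpent-3-en-1-yl 3-methylbut-2-enoate
Conditions: (NH4)2Ce(NO3)6 (2.5 equiv), MeCN/H2O, 0 °C, short reaction time
Reagents that add atoms: water, O
Why: Oxidative demethylation of the 1,4-dimethoxyarene by two one-electron oxidations with tetravalent cerium, water adding at the two methoxy-bearing carbons and methanol leaving to give the p-quinone; a brief reaction at 0 °C should spare the furan, the prenyl alkene and the ester, and the stereocentre is remote.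

**Compound list**

1 | 2,5-dimethoxybenzaldehyde | COc1ccc(OC)c(C=O)c1 | starting material
2 | 1-(2,5-dimethoxyphenyl)prop-2-en-1-ol (racemic) | C=CC(O)c1cc(OC)ccc1OC | intermediate
3 | 2,3-dibromopropene | C=C(Br)CBr | starting material
4 | sodium 1-(2,5-dimethoxyphenyl)prop-2-en-1-olate | C=CC([O-])c1cc(OC)ccc1OC.[Na+] | intermediate
5 | 2-{1-[(2-bromoprop-2-en-1-yl)oxy]prop-2-en-1-yl}-1,4-dimethoxybenzene (racemic) | C=CC(OCC(Br)=C)c1cc(OC)ccc1OC | intermediate
6 | 4-methylpent-3-en-1-ol | CC(C)=CCCO | starting material
7 | 4-methylpent-3-enal | CC(C)=CCC=O | intermediate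
8 | 2-({[1-(2,5-dimethoxyphenyl)prop-2-en-1-yl]oxy}methyl)-6-methylhepta-1,5-dien-3-ol (all four stereoisomers) | CC(C)=CCC(O)C(=C)COC(C=C)c1cc(OC)ccc1OC | intermediate
9 | 2-({[1-(2,5-dimethoxyphenyl)prop-2-en-1-yl]oxy}methyl)-6-methylhepta-1,5-dien-3-one (racemic) | CC(C)=CCC(=O)C(=C)COC(C=C)c1cc(OC)ccc1OC | intermediate
10 | (3S)-2-({[1-(2,5-dimethoxyphenyl)prop-2-en-1-yl]oxy}methyl)-6-methylhepta-1,5-dien-3-ol (both epimers at the aryl-bearing carbon) | CC(C)=CC[C@H](O)C(=C)COC(C=C)c1cc(OC)ccc1OC | intermediate
11 | 3-methylbut-2-enoic acid | CC(C)=CC(=O)O | starting material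
12 | (3S)-2-({[1-(2,5-dimethoxyphenyl)prop-2-en-1-yl]oxy}methyl)-6-methylhepta-1,5-dien-3-yl 3-methylbut-2-enoate (both epimers at the aryl-bearing carbon) | CC(C)=CC[C@H](OC(=O)C=C(C)C)C(=C)COC(C=C)c1cc(OC)ccc1OC | intermediate
13 | (1S)-1-[5-(2,5-dimethoxyphenyl)-2,5-dihydrofuran-3-yl]-4-methylpent-3-en-1-yl 3-methylbut-2-enoate (both epimers at the aryl-bearing ring carbon) | CC(C)=CC[C@H](OC(=O)C=C(C)C)C1=CC(c2cc(OC)ccc2OC)OC1 | intermediate
14 | (1S)-1-[5-(2,5-dimethoxyphenyl)furan-3-yl]-4-methylpent-3-en-1-yl 3-methylbut-2-enoate | CC(C)=CC[C@H](OC(=O)C=C(C)C)c1coc(-c2cc(OC)ccc2OC)c1 | intermediate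
15 | (1S)-1-[5-(3,6-dioxocyclohexa-1,4-dien-1-yl)furan-3-yl]-4-methylpent-3-en-1-yl 3-methylbut-2-enoate | CC(C)=CC[C@H](OC(=O)C=C(C)C)c1coc(C2=CC(=O)C=CC2=O)c1 | target

**Step count and risks**

Total step count: 10. Longest linear sequence: 9 steps (steps 1, 2 and 4 to 10); step 3 prepares the aldehyde branch.

The three steps most likely to fail:

Step 8 (ring-closing metathesis). The closure onto the 1,1-disubstituted alkene may be slow, because that alkene is flanked by the carbon carrying the bulky acyloxy group. Intermolecular metathesis through the vinyl groups, or ruthenium hydride-induced migration of double bonds, could then take over. The fallback changes the order of ring closure and acylation and sets out from alcohol 10. The free allylic hydroxyl is smaller and is known to speed metathesis at the neighbouring alkene. Treatment of 10 with the second-generation Hoveyda–Grubbs catalyst RuCl2(=CH-C6H4-2-OiPr)(H2IMes) in dilute CH2Cl2 at 40 °C should give (1S)-1-[5-(2,5-dimethoxyphenyl)-2,5-dihydrofuran-3-yl]-4-methylpent-3-en-1-ol F1. Esterification of this alcohol with acid 11 (DCC, DMAP, CH2Cl2) then comes back to the route at 13.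

Step 10 (oxidative demethylation). One-electron oxidation of the electron-rich 2-arylfuran, whose C5 position is unsubstituted, may compete with demethylation and lead to oxidative opening of the furan ring. The fallback reverses the order of the last two operations so that no furan meets the cerium oxidant, and sets out from dihydrofuran 13. Oxidation of 13 with (NH4)2Ce(NO3)6 in MeCN/H2O at 0 °C should give (1S)-1-[5-(3,6-dioxocyclohexa-1,4-dien-1-yl)-2,5-dihydrofuran-3-yl]-4-methylpent-3-en-1-yl 3-methylbut-2-enoate F2. DDQ in 1,4-dioxane at 60 to 80 °C should then dehydrogenate the dihydrofuran ring, by hydride abstraction from the ring CH2 next to oxygen and loss of the proton next to the quinone, and arrive at 15. Should the quinone rearrange by internal redox to the furyl hydroquinone (1S)-1-[5-(2,5-dihydroxyphenyl)furan-3-yl]-4-methylpent-3-en-1-yl 3-methylbut-2-enoate F3, the same DDQ treatment would oxidise it to 15 as well.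

Step 4 (Nozaki–Hiyama–Kishi coupling). Insertion into the 1,1-disubstituted vinylic C–Br bond may be sluggish. During a long reaction the β,γ double bond of aldehyde 7 can drift into conjugation, or the aldehyde can self-condense under the Lewis-acidic chromium salts. The fallback replaces the aldehyde addition by acylation of an alkenyllithium with a stable amide and sets out from bromide 5. Bromine–lithium exchange with t-BuLi (2 equiv) in Et2O at −78 °C should give [3-{[1-(2,5-dimethoxyphenyl)prop-2-en-1-yl]oxy}prop-1-en-2-yl]lithium F4. This is trapped with the Weinreb amide N-methoxy-N,4-dimethylpent-3-enamide F5, which is made from commercial 4-methylpent-3-enoic acid and N,O-dimethylhydroxylamine hydrochloride with a carbodiimide. The acylation gives enone 9 directly, so the route is rejoined at 9 and compounds 7 and 8 and step 5 are no longer needed. The low temperature is needed so that exchange outruns deprotonation of the doubly activated ether C–H.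

**Further compounds**

F1 | step 8 | (1S)-1-[5-(2,5-dimethoxyphenyl)-2,5-dihydrofuran-3-yl]-4-methylpent-3-en-1-ol (both epimers at the aryl-bearing ring carbon) | CC(C)=CC[C@H](O)C1=CC(c2cc(OC)ccc2OC)OC1
F2 | step 10 | (1S)-1-[5-(3,6-dioxocyclohexa-1,4-dien-1-yl)-2,5-dihydrofuran-3-yl]-4-methylpent-3-en-1-yl 3-methylbut-2-enoate (both epimers at the quinone-bearing ring carbon) | CC(C)=CC[C@H](OC(=O)C=C(C)C)C1=CC(C2=CC(=O)C=CC2=O)OC1
F3 | step 10 | (1S)-1-[5-(2,5-dihydroxyphenyl)furan-3-yl]-4-methylpent-3-en-1-yl 3-methylbut-2-enoate | CC(C)=CC[C@H](OC(=O)C=C(C)C)c1coc(-c2cc(O)ccc2O)c1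
F4 | step 4 | [3-{[1-(2,5-dimethoxyphenyl)prop-2-en-1-yl]oxy}prop-1-en-2-yl]lithium (racemic) | [Li]C(=C)COC(C=C)c1cc(OC)ccc1OC
F5 | step 4 | N-methoxy-N,4-dimethylpent-3-enamide | CC(C)=CCC(=O)N(C)OC
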